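**Retrosynthetic overview**
1. C9–C10 is cut first: a catalytic enantioselective addition of an (E)-dienylzinc to a (Z)-β,γ-unsaturated aldehyde forms the C–C bond, the 10E alkene and the 9R carbinol in one operation. This replaces the usual chiral-pool epoxide, ynone-reduction or C12=C13 Wittig plans.
2. The dienylzinc comes from (3Z,6Z)-nona-3,6-dien-1-yne by hydroboration and B→Zn exchange; the enyne comes from a Z-Wittig of the (Z)-hex-3-enyl ylide with TMS-propynal.
3. The aldehyde (C1–C9) comes from a Z-Wittig at C6=C7 on a C1–C6 keto-aldehyde, which is made by ortho-lithiation of bis-SEM 5-methoxyresorcinol and opening of ε-caprolactone.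
4. End game: fluoride removal of both SEM groups, so no acid touches the dienyl carbinol.
5. Rings: none is formed; the arene is bought as 5-methoxyresorcinol and the lactone ring is only opened.

**Assumptions and abbreviations**
- The target is the 9R enantiomer as drawn: (6Z,9R,10E,12Z,15Z)-1-(2,6-dihydroxy-4-methoxyphenyl)-9-hydroxyoctadeca-6,10,12,15-tetraen-1-one.
- Ar* = 4-methoxy-2,6-bis{[2-(trimethylsilyl)ethoxy]methoxy}phenyl, attached through C1 (the carbon between the two OSEM groups).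
- (−)-MIB = (2S)-(−)-3-exo-morpholinoisoborneol, taken as commercially available.
- Step 5 is run immediately before step 10; aldehyde 10 is not stored.

**Route**

Step 1
Reactants: 1 5-methoxyresorcinol
Product: 2 1-methoxy-3,5-bis{[2-(trimethylsilyl)ethoxy]methoxy}benzene
Conditions: SEMCl (2.4 equiv), i-Pr2NEt (3 equiv), CH2Cl2, 0 °C → rt
Reagents that add atoms: 2-(trimethylsilyl)ethoxymethyl chloride C[Si](C)(C)CCOCCl
Why: Williamson-type O-alkylation of both phenols by the reactive chloromethyl ether; SEM is chosen because it directs ortho-lithiation and is later removed by fluoride.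

Step 2
Reactants: 2 1-methoxy-3,5-bis{[2-(trimethylsilyl)ethoxy]methoxy}benzene; 3 ε-caprolactone
Product: 5 6-hydroxy-1-(Ar*)hexan-1-one, via aryllithium 4 (not isolated)
Conditions: n-BuLi (1.1 equiv), THF, 0 °C, 1 h; cannulate into 3 (1.5 equiv), THF, −78 °C; aq NH4Cl
Reagents that add atoms: n-butyllithium [Li]CCCC (lithium only in intermediate 4)
Why: Directed ortho-metalation occurs at the position flanked by the two acetal-type OSEM groups (stronger directors than OMe), and acyl substitution on the lactone stops at the ketone because the di-ortho-substituted aryl ketone is too hindered for a second addition.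

Step 3
Reactants: 5 6-hydroxy-1-(Ar*)hexan-1-one
Product: 6 6-(Ar*)-6-oxohexanal
Conditions: Dess–Martin periodinane (1.3 equiv), NaHCO3, CH2Cl2, 0 °C → rt
Reagents that add atoms: none
Why: Dess–Martin oxidation takes the primary alcohol to the aldehyde under near-neutral conditions that leave the SEM acetals and the ketone untouched.

Step 4
Reactants: 6 6-(Ar*)-6-oxohexanal; 7 (3-hydroxypropyl)triphenylphosphonium bromide
Product: 9 (Z)-9-hydroxy-1-(Ar*)non-6-en-1-one, via oxido ylide 8 (not isolated)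
Conditions: 7 (1.5 equiv), NaHMDS (3.0 equiv), THF, 0 °C; then 6, −78 °C → rt; aq NH4Cl
Reagents that add atoms: sodium hexamethyldisilazide C[Si](C)(C)[N-][Si](C)(C)C.[Na+] (sodium only in intermediate 8)
Why: Wittig olefination with a non-stabilised ylide under lithium-free conditions gives the Z alkene kinetically, and the aldehyde reacts far faster than the shielded aryl ketone.

Step 5
Reactants: 9 (Z)-9-hydroxy-1-(Ar*)non-6-en-1-one
Product: 10 (Z)-9-(Ar*)-9-oxonon-3-enal
Conditions: Dess–Martin periodinane (1.5 equiv), NaHCO3 (5 equiv), CH2Cl2, 0 °C, 40 min; cold pentane filtration, used crude at once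
Reagents that add atoms: none
Why: Buffered Dess–Martin oxidation is the standard way to reach (Z)-β,γ-unsaturated aldehydes without base- or acid-induced migration of the alkene into conjugation.

Step 6
Reactants: 11 (Z)-hex-3-en-1-ol
Product: 12 (Z)-1-iodohex-3-ene
Conditions: I2, PPh3, imidazole, CH2Cl2, 0 °C → rt
Reagents that add atoms: iodine II
Why: Appel-type (Garegg–Samuelsson) iodination replaces the primary hydroxyl by SN2 without touching the Z alkene.

Step 7
Reactants: 12 (Z)-1-iodohex-3-ene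
Product: 13 [(Z)-hex-3-en-1-yl]triphenylphosphonium iodide
Conditions: PPh3 (1.1 equiv), MeCN, reflux, 16 h
Reagents that add atoms: triphenylphosphine c1ccc(cc1)P(c1ccccc1)c1ccccc1
Why: SN2 quaternisation of triphenylphosphine by the primary iodide.

Step 8
Reactants: 13 [(Z)-hex-3-en-1-yl]triphenylphosphonium iodide; 14 3-(trimethylsilyl)prop-2-ynal
Product: 16 trimethyl[(3Z,6Z)-nona-3,6-dien-1-yn-1-yl]silane, via hexenylidene ylide 15 (not isolated)
Conditions: NaHMDS (1.0 equiv), THF, −78 → 0 °C; then 14, −90 °C → rt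
Reagents that add atoms: none
Why: Z-selective Wittig olefination of the non-stabilised ylide with the ynal gives the cis-enyne (typically about 10:1 Z:E), with the minor isomer removable on AgNO3-silica.

Step 9
Reactants: 16 trimethyl[(3Z,6Z)-nona-3,6-dien-1-yn-1-yl]silane
Product: 17 (3Z,6Z)-nona-3,6-dien-1-yne
Conditions: K2CO3 (0.2 equiv), MeOH, 0 °C → rt; pentane extraction, kept as a titrated toluene solution (volatile)
Reagents that add atoms: none
Why: Base-catalysed methanolysis of the C(sp)–Si bond frees the terminal alkyne without affecting the skipped Z,Z-diene.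

Step 10
Reactants: 17 (3Z,6Z)-nona-3,6-dien-1-yne; 10 (Z)-9-(Ar*)-9-oxonon-3-enal
Product: 20 (6Z,9R,10E,12Z,15Z)-9-hydroxy-1-(Ar*)octadeca-6,10,12,15-tetraen-1-one, via dienylborane 18 (not isolated), via dienylzinc 19 (not isolated)
Conditions: Cy2BH (1.5 equiv, from BH3·SMe2 + cyclohexene), 17 (1.6 equiv), toluene, 0 °C → rt; Et2Zn (1.6 equiv), −78 °C; (−)-MIB (5 mol%); 10 (1.0 equiv, slow addition), −20 → 0 °C; aq NH4Cl
Reagents that add atoms: dicyclohexylborane B(C1CCCCC1)C1CCCCC1 (atoms only in intermediate 18); diethylzinc CC[Zn]CC (atoms only in intermediate 19)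
Why: Oppolzer–Radinov/Walsh asymmetric alkenylzinc addition: syn-hydroboration of the terminal alkyne by the bulky borane (faster than the Z-alkenes) fixes 10E, B→Zn exchange keeps the geometry, and the (−)-MIB–zinc catalyst delivers the dienyl group to the Si face of the aldehyde (the sense that gives (S)-1-phenylpropanol from PhCHO/Et2Zn), which here is 9R, while the hindered ketone and SEM ethers are inert to organozincs.

Step 11
Reactants: 20 (6Z,9R,10E,12Z,15Z)-9-hydroxy-1-(Ar*)octadeca-6,10,12,15-tetraen-1-one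
Product: 21 (6Z,9R,10E,12Z,15Z)-1-(2,6-dihydroxy-4-methoxyphenyl)-9-hydroxyoctadeca-6,10,12,15-tetraen-1-one
Conditions: TBAF (6 equiv), ethylenediamine (5 equiv), THF/DMPU, 45 °C, dark, argon; aq NH4Cl (pH about 6)
Reagents that add atoms: none
Why: Fluoride attack at silicon fragments each SEM group (β-silyl elimination to ethene, formaldehyde and the ortho-acyl-stabilised phenoxide) under non-acidic conditions that do not ionise the dienyl carbinol or move the skipped alkenes, with ethylenediamine trapping the formaldehyde.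

**Compound list**
1 | 5-methoxyresorcinol (5-methoxybenzene-1,3-diol) | COc1cc(O)cc(O)c1 | starting material
2 | 1-methoxy-3,5-bis{[2-(trimethylsilyl)ethoxy]methoxy}benzene | COc1cc(OCOCC[Si](C)(C)C)cc(OCOCC[Si](C)(C)C)c1 | intermediate
3 | ε-caprolactone (oxepan-2-one) | O=C1CCCCCO1 | starting material
4 | (4-methoxy-2,6-bis{[2-(trimethylsilyl)ethoxy]methoxy}phenyl)lithium | [Li]c1c(OCOCC[Si](C)(C)C)cc(OC)cc1OCOCC[Si](C)(C)C | intermediate (not isolated)
5 | 6-hydroxy-1-(4-methoxy-2,6-bis{[2-(trimethylsilyl)ethoxy]methoxy}phenyl)hexan-1-one | OCCCCCC(=O)c1c(OCOCC[Si](C)(C)C)cc(OC)cc1OCOCC[Si](C)(C)C | intermediate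
6 | 6-(4-methoxy-2,6-bis{[2-(trimethylsilyl)ethoxy]methoxy}phenyl)-6-oxohexanal | O=CCCCCC(=O)c1c(OCOCC[Si](C)(C)C)cc(OC)cc1OCOCC[Si](C)(C)C | intermediate
7 | (3-hydroxypropyl)triphenylphosphonium bromide | OCCC[P+](c1ccccc1)(c1ccccc1)c1ccccc1.[Br-] | starting material
8 | sodium 3-(triphenyl-λ5-phosphanylidene)propan-1-olate (oxido ylide) | [Na+].[O-]CCC=P(c1ccccc1)(c1ccccc1)c1ccccc1 | intermediate (not isolated)
9 | (Z)-9-hydroxy-1-(4-methoxy-2,6-bis{[2-(trimethylsilyl)ethoxy]methoxy}phenyl)non-6-en-1-one | OCC/C=C\CCCCC(=O)c1c(OCOCC[Si](C)(C)C)cc(OC)cc1OCOCC[Si](C)(C)C | intermediate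
10 | (Z)-9-(4-methoxy-2,6-bis{[2-(trimethylsilyl)ethoxy]methoxy}phenyl)-9-oxonon-3-enal | O=CC/C=C\CCCCC(=O)c1c(OCOCC[Si](C)(C)C)cc(OC)cc1OCOCC[Si](C)(C)C | intermediate
11 | (Z)-hex-3-en-1-ol | CC/C=C\CCO | starting material
12 | (Z)-1-iodohex-3-ene | CC/C=C\CCI | intermediate
13 | [(Z)-hex-3-en-1-yl]triphenylphosphonium iodide | CC/C=C\CC[P+](c1ccccc1)(c1ccccc1)c1ccccc1.[I-] | intermediate
14 | 3-(trimethylsilyl)prop-2-ynal | C[Si](C)(C)C#CC=O | starting material
15 | [(Z)-hex-3-en-1-ylidene]triphenyl-λ5-phosphane (ylide) | CC/C=C\CC=P(c1ccccc1)(c1ccccc1)c1ccccc1 | intermediate (not isolated)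
16 | trimethyl[(3Z,6Z)-nona-3,6-dien-1-yn-1-yl]silane | CC/C=C\C/C=C\C#C[Si](C)(C)C | intermediate
17 | (3Z,6Z)-nona-3,6-dien-1-yne | CC/C=C\C/C=C\C#C | intermediate
18 | dicyclohexyl[(1E,3Z,6Z)-nona-1,3,6-trien-1-yl]borane | CC/C=C\C/C=C\C=C\B(C1CCCCC1)C1CCCCC1 | intermediate (not isolated)
19 | ethyl[(1E,3Z,6Z)-nona-1,3,6-trien-1-yl]zinc | CC/C=C\C/C=C\C=C\[Zn]CC | intermediate (not isolated)
20 | (6Z,9R,10E,12Z,15Z)-9-hydroxy-1-(4-methoxy-2,6-bis{[2-(trimethylsilyl)ethoxy]methoxy}phenyl)octadeca-6,10,12,15-tetraen-1-one | CC/C=C\C/C=C\C=C\[C@H](O)C/C=C\CCCCC(=O)c1c(OCOCC[Si](C)(C)C)cc(OC)cc1OCOCC[Si](C)(C)C | intermediate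
21 | (6Z,9R,10E,12Z,15Z)-1-(2,6-dihydroxy-4-methoxyphenyl)-9-hydroxyoctadeca-6,10,12,15-tetraen-1-one | CC/C=C\C/C=C\C=C\[C@H](O)C/C=C\CCCCC(=O)c1c(O)cc(OC)cc1O | target

**Step count**
Total steps: 11. Longest linear sequence: 7 (steps 1, 2, 3, 4, 5, 10, 11; the enyne branch, steps 6–11, is 6).

**Three steps most likely to fail, each with a fallback**

Step 10 (together with the aldehyde from step 5). The β,γ-enal 10 may slip into conjugation or enolise under the zinc aminoalkoxide, and a linear aliphatic aldehyde may give only moderate ee. The fallback keeps the asymmetric dienylzinc addition but runs it on a robust saturated aldehyde and forms C6=C7 last by Wittig; it sets out from 17 (and uses keto-aldehyde 6) and comes back to the route at 21. Dienylzinc 19, made from 17 exactly as in step 10, is added under (−)-MIB catalysis to commercial 3-[(tert-butyldimethylsilyl)oxy]propanal to give (3R,4E,6Z,9Z)-1-[(tert-butyldimethylsilyl)oxy]dodeca-4,6,9-trien-3-ol F1. TBDPSCl/imidazole gives the 3-O-TBDPS bis-silyl ether F2, and PPTS in EtOH removes only the primary TBS group to give (3R,4E,6Z,9Z)-3-[(tert-butyldiphenylsilyl)oxy]dodeca-4,6,9-trien-1-ol F3. I2/PPh3/imidazole gives the primary iodide F4, and PPh3 in MeCN (i-Pr2NEt, 60 °C) gives the phosphonium iodide F5. NaHMDS at −78 °C gives the ylide F6, which reacts with 6 to give the 9-O-TBDPS ether of 20 F7. TBAF/ethylenediamine then removes the TBDPS and both SEM groups to give 21.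

Step 11. Aryl SEM ethers can be slow to cleave with fluoride, and forcing the conditions puts the polyene dienol at risk. The fallback swaps the phenol protecting groups before the sensitive carbinol exists; it sets out from 9 and comes back at 21. HCl in MeOH at 45 °C strips both SEM groups from the robust alcohol 9 to give (Z)-1-(2,6-dihydroxy-4-methoxyphenyl)-9-hydroxynon-6-en-1-one F8. TBSCl/imidazole/DMAP in DMF gives the tris-TBS ether F9, and CSA in MeOH at 0 °C cleaves only the primary alkyl silyl ether to give the bis(aryl-TBS) alcohol F10. Buffered Dess–Martin oxidation gives the bis(aryl-TBS) aldehyde F11, and the step-10 protocol with 17 gives the bis(aryl-TBS) carbinol F12. TBAF/AcOH in THF at 0 °C (minutes) then gives 21.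

Step 4. The oxido ylide may give eroded Z-selectivity, and the 1,6-keto-aldehyde 6 can undergo aldol side reactions under base. The fallback replaces the Wittig by a Z-selective cross-metathesis and avoids 6 altogether; it sets out from 2 and comes back at 9. Commercial hept-6-enoic acid is converted with CDI and MeNHOMe·HCl into N-methoxy-N-methylhept-6-enamide F13. Aryllithium 4, made from 2 as in step 2, adds to it to give 1-(Ar*)hept-6-en-1-one F14. Cross-metathesis of F14 with excess but-3-en-1-ol using a Z-selective cyclometalated ruthenium catalyst (THF, 35 °C) gives 9.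

**Further compounds**
F1 | step 10 | (3R,4E,6Z,9Z)-1-[(tert-butyldimethylsilyl)oxy]dodeca-4,6,9-trien-3-ol | CC/C=C\C/C=C\C=C\[C@H](O)CCO[Si](C)(C)C(C)(C)C
F2 | step 10 | (3R,4E,6Z,9Z)-1-[(tert-butyldimethylsilyl)oxy]-3-[(tert-butyldiphenylsilyl)oxy]dodeca-4,6,9-triene | CC/C=C\C/C=C\C=C\[C@H](O[Si](c1ccccc1)(c1ccccc1)C(C)(C)C)CCO[Si](C)(C)C(C)(C)C
F3 | step 10 | (3R,4E,6Z,9Z)-3-[(tert-butyldiphenylsilyl)oxy]dodeca-4,6,9-trien-1-ol | CC/C=C\C/C=C\C=C\[C@H](O[Si](c1ccccc1)(c1ccccc1)C(C)(C)C)CCO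
F4 | step 10 | tert-butyl{[(3R,4E,6Z,9Z)-1-iodododeca-4,6,9-trien-3-yl]oxy}diphenylsilane | CC/C=C\C/C=C\C=C\[C@H](O[Si](c1ccccc1)(c1ccccc1)C(C)(C)C)CCI
F5 | step 10 | {(3R,4E,6Z,9Z)-3-[(tert-butyldiphenylsilyl)oxy]dodeca-4,6,9-trien-1-yl}triphenylphosphonium iodide | CC/C=C\C/C=C\C=C\[C@H](O[Si](c1ccccc1)(c1ccccc1)C(C)(C)C)CC[P+](c1ccccc1)(c1ccccc1)c1ccccc1.[I-]
F6 | step 10 | {(3R,4E,6Z,9Z)-3-[(tert-butyldiphenylsilyl)oxy]dodeca-4,6,9-trien-1-ylidene}triphenyl-λ5-phosphane (ylide) | CC/C=C\C/C=C\C=C\[C@H](O[Si](c1ccccc1)(c1ccccc1)C(C)(C)C)CC=P(c1ccccc1)(c1ccccc1)c1ccccc1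
F7 | step 10 | (6Z,9R,10E,12Z,15Z)-9-[(tert-butyldiphenylsilyl)oxy]-1-(4-methoxy-2,6-bis{[2-(trimethylsilyl)ethoxy]methoxy}phenyl)octadeca-6,10,12,15-tetraen-1-one | CC/C=C\C/C=C\C=C\[C@H](O[Si](c1ccccc1)(c1ccccc1)C(C)(C)C)C/C=C\CCCCC(=O)c1c(OCOCC[Si](C)(C)C)cc(OC)cc1OCOCC[Si](C)(C)C
F8 | step 11 | (Z)-1-(2,6-dihydroxy-4-methoxyphenyl)-9-hydroxynon-6-en-1-one | OCC/C=C\CCCCC(=O)c1c(O)cc(OC)cc1O
F9 | step 11 | (Z)-9-[(tert-butyldimethylsilyl)oxy]-1-{2,6-bis[(tert-butyldimethylsilyl)oxy]-4-methoxyphenyl}non-6-en-1-one | CC(C)(C)[Si](C)(C)OCC/C=C\CCCCC(=O)c1c(O[Si](C)(C)C(C)(C)C)cc(OC)cc1O[Si](C)(C)C(C)(C)C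
F10 | step 11 | (Z)-1-{2,6-bis[(tert-butyldimethylsilyl)oxy]-4-methoxyphenyl}-9-hydroxynon-6-en-1-one | OCC/C=C\CCCCC(=O)c1c(O[Si](C)(C)C(C)(C)C)cc(OC)cc1O[Si](C)(C)C(C)(C)C
F11 | step 11 | (Z)-9-{2,6-bis[(tert-butyldimethylsilyl)oxy]-4-methoxyphenyl}-9-oxonon-3-enal | O=CC/C=C\CCCCC(=O)c1c(O[Si](C)(C)C(C)(C)C)cc(OC)cc1O[Si](C)(C)C(C)(C)C
F12 | step 11 | (6Z,9R,10E,12Z,15Z)-1-{2,6-bis[(tert-butyldimethylsilyl)oxy]-4-methoxyphenyl}-9-hydroxyoctadeca-6,10,12,15-tetraen-1-one | CC/C=C\C/C=C\C=C\[C@H](O)C/C=C\CCCCC(=O)c1c(O[Si](C)(C)C(C)(C)C)cc(OC)cc1O[Si](C)(C)C(C)(C)C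
F13 | step 4 | N-methoxy-N-methylhept-6-enamide | C=CCCCCC(=O)N(C)OC
F14 | step 4 | 1-(4-methoxy-2,6-bis{[2-(trimethylsilyl)ethoxy]methoxy}phenyl)hept-6-en-1-one | C=CCCCCC(=O)c1c(OCOCC[Si](C)(C)C)cc(OC)cc1OCOCC[Si](C)(C)C
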